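**Retrosynthetic overview**

1. Target: (2R,5S,6S,8S,9S)-2,8-dibromo-9-chloro-1,1,5,9-tetramethylspiro[5.5]undecane. These spiro locants are used for all spirocycles: ring A = C1 (CMe2), C2 (CHBr), C3, C4, C5 (CHMe), C6 (spiro); ring B = C6, C7, C8 (CHBr), C9 (CMeCl), C10, C11.
2. Ring B is carried as a para-substituted phenol. The enabling feature is the oxygen on C9, para to C6 in ring B: as a phenoxide it makes C6 nucleophilic, so C6 can displace a mesylate on C5 and close ring A through the C5–C6 bond (dearomative spiroalkylation); the benzylic gem-dimethyl carbon C1 holds the tether.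
3. Disconnections: C2–Br ⇐ C2=C3 alkenyl bromide ⇐ C2 ketone; C9–Cl, C9–Me and C8–Br ⇐ C9 ketone of the hydrogenated dienone; C5–C6 ⇐ phenoxide + (R)-mesylate; C3–C4 ⇐ methyl ketone enolate + (R)-2-methyloxirane; C1 ⇐ double methylation of 4-hydroxyphenylacetone.
4. Ring order: ring B is present from the start as the arene; ring A is closed in step 5. Stereocentres: C5 (chiral pool, inversion), C6 and C8 (catalyst-controlled site-selective bromination), C9 (axial methyl delivery, retentive chlorination), C2 (hydrogen-atom-transfer hydrogenation).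

Key step: step 5

Assumption (remark on the chemistry): in step 7 whichever catalyst enantiomer brominates the methylene leading to the (6S,8S) series is used.

**Route**

Step 1
Reactants: 1 1-(4-hydroxyphenyl)propan-2-one
Product: 2 1-[4-(tert-butyldimethylsilyloxy)phenyl]propan-2-one
Conditions: t-BuMe2SiCl, imidazole, DMF, rt
Reagents that add atoms: tert-butyldimethylsilyl chloride, CC(C)(C)[Si](C)(C)Cl
Why: O-silylation of the phenol keeps the oxygen inert to the bases of steps 2 and 3 and lets fluoride release the phenoxide in the key step.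

Step 2
Reactants: 2 1-[4-(tert-butyldimethylsilyloxy)phenyl]propan-2-one
Product: 4 3-[4-(tert-butyldimethylsilyloxy)phenyl]-3-methylbutan-2-one, via monomethyl ketone 3 (not isolated)
Conditions: NaH (2.2 equiv), MeI (2.3 equiv), THF, 0 °C → rt
Reagents that add atoms: iodomethane, CI
Why: Double enolate C-methylation at the more acidic benzylic α-carbon should build the quaternary carbon that becomes C1; no stereocentre is formed.

Step 3
Reactants: 4 3-[4-(tert-butyldimethylsilyloxy)phenyl]-3-methylbutan-2-one; 5 (R)-2-methyloxirane
Product: 7 (6R)-6-hydroxy-2-methyl-2-[4-(tert-butyldimethylsilyloxy)phenyl]heptan-3-one, via lithium enolate 6 (not isolated)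
Conditions: LiN(i-Pr)2, THF, −78 °C; then 5, LiClO4, −78 °C → rt; aq NH4Cl
Reagents that add atoms: none
Why: LiClO4-promoted opening of the epoxide by the ketone enolate at the unsubstituted carbon forms the future C3–C4 bond; the ketone has a single enolisable α-carbon and the (R) carbinol carbon (future C5) is not touched.

Step 4
Reactants: 7 (6R)-6-hydroxy-2-methyl-2-[4-(tert-butyldimethylsilyloxy)phenyl]heptan-3-one
Product: 8 (2R)-6-methyl-5-oxo-6-[4-(tert-butyldimethylsilyloxy)phenyl]heptan-2-yl methanesulfonate
Conditions: MeSO2Cl, Et3N, CH2Cl2, 0 °C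
Reagents that add atoms: methanesulfonyl chloride, CS(=O)(=O)Cl
Why: O-sulfonylation of the secondary alcohol with retention gives the leaving group for the key step.

Step 5
Reactants: 8 (2R)-6-methyl-5-oxo-6-[4-(tert-butyldimethylsilyloxy)phenyl]heptan-2-yl methanesulfonate
Product: 10 (5S)-1,1,5-trimethylspiro[5.5]undeca-7,10-diene-2,9-dione, via tetrabutylammonium phenoxide 9 (not isolated)
Conditions: Bu4NF (1.05 equiv), THF (0.005 M), 0 °C → 60 °C
Reagents that add atoms: none
Why: Fluoride removes the silyl group, and the phenoxide 9 attacks the mesylate carbon through its para carbon (future C6) in an intramolecular SN2 displacement that gives the cross-conjugated dienone directly (para-alkylative dearomatisation, Ar1-6 phenoxide participation). The closest known reaction type is the intramolecular para-C-alkylation of phenoxides by tethered sulfonates to give spirocyclohexa-2,5-dienones. Ring A is closed in a 6-exo-tet mode by the C5–C6 bond, and the same event creates the all-carbon spiro centre next to the quaternary C1. The only new stereocentre, C5, is set by inversion of the (R)-mesylate and becomes S; C6 is not yet stereogenic because ring B is a symmetric dienone. The step needs C- over O-alkylation (the oxygen cannot reach the tether and high dilution suppresses the intermolecular path), para over ortho attack (ortho attack would need a seven-membered ring at a non-activated carbon) and substitution over enolate formation or elimination, which the weak basicity of the phenoxide and the gem-dialkyl effect of C1 should secure.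

Step 6
Reactants: 10 (5S)-1,1,5-trimethylspiro[5.5]undeca-7,10-diene-2,9-dione
Product: 11 (5S)-1,1,5-trimethylspiro[5.5]undecane-2,9-dione
Conditions: H2 (1 atm), 10 % Pd/C, EtOAc, rt
Reagents that add atoms: none
Why: Heterogeneous catalytic hydrogenation saturates both enone double bonds and leaves the ketones and C5 untouched; ring B becomes a chair with C1 equatorial and C5 axial, which in turn holds the 5-methyl group axial on ring A.

Step 7
Reactants: 11 (5S)-1,1,5-trimethylspiro[5.5]undecane-2,9-dione
Product: 12 (5S,6S,8S)-8-bromo-1,1,5-trimethylspiro[5.5]undecane-2,9-dione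
Conditions: trans-4,5-diphenylimidazolidine (20 mol %, enantiomer chosen for the (5S,6S,8S) product), PhCO2H (20 mol %), 4,4-dibromo-2,6-di-tert-butylcyclohexa-2,5-dien-1-one (1.0 equiv), THF, −30 °C
Reagents that add atoms: 4,4-dibromo-2,6-di-tert-butylcyclohexa-2,5-dien-1-one, CC(C)(C)C1=CC(Br)(Br)C=C(C(C)(C)C)C1=O
Why: Enamine-mediated asymmetric α-bromination of a ketone: only the unhindered C9 ketone condenses with the twofold-symmetric amine, the catalyst selects one of the two diastereotopic α-methylenes (this desymmetrisation sets C6), and the bromine at C8 should end equatorial, trans to the axial C5 branch, since an axial bromine would be 1,3-diaxial to C5 and the α-bromoketone can equilibrate by enolisation.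

Step 8
Reactants: 12 (5S,6S,8S)-8-bromo-1,1,5-trimethylspiro[5.5]undecane-2,9-dione
Product: 13 (5S,6S,8S,9S)-8-bromo-9-hydroxy-1,1,5,9-tetramethylspiro[5.5]undecan-2-one
Conditions: AlMe3 and 2,6-di-tert-butyl-4-methylphenol (2 equiv per Al), toluene, rt, to give MeAl(OAr)2; then 12, −78 °C; MeLi, −78 °C; cold 1 M HCl
Reagents that add atoms: methyllithium, [Li]C
Why: Amphiphilic carbonyl methylation: the bulky aluminium aryloxide binds the unhindered C9 carbonyl on its equatorial side and leaves the neopentyl C2 ketone free, so MeLi should add to C9 along the axial trajectory, placing the methyl axial and the hydroxyl equatorial, trans to the C8 bromine.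

Step 9
Reactants: 13 (5S,6S,8S,9S)-8-bromo-9-hydroxy-1,1,5,9-tetramethylspiro[5.5]undecan-2-one
Product: 15 (5S,6S,8S,9S)-8-bromo-9-chloro-1,1,5,9-tetramethylspiro[5.5]undecan-2-one, via chlorosulfite 14 (not isolated)
Conditions: SOCl2, CH2Cl2, 0 °C; then TiCl4 (10 mol %), −78 °C → 0 °C
Reagents that add atoms: thionyl chloride, O=S(Cl)Cl
Why: Chlorodehydroxylation of the tertiary alcohol through its chlorosulfite with TiCl4-assisted front-side collapse (SNi, retention), so chlorine should take the equatorial position of the hydroxyl, cis to C5 and trans to bromine; ionised material bridged by the neighbouring bromine is opened anti to it and converges on the same isomer.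

Step 10
Reactants: 15 (5S,6S,8S,9S)-8-bromo-9-chloro-1,1,5,9-tetramethylspiro[5.5]undecan-2-one
Product: 16 (5S,6S,8S,9S)-2,8-dibromo-9-chloro-1,1,5,9-tetramethylspiro[5.5]undec-2-ene
Conditions: P(OPh)3, Br2, Et3N, CH2Cl2, −60 °C → reflux
Reagents that add atoms: bromine, BrBr
Why: Conversion of an enolisable ketone into an alkenyl bromide with (PhO)3PBr2 and Et3N (oxyphosphonium activation, bromide addition, loss of HBr): C3 is the only α-carbon with hydrogen, and the equatorial halides of ring B have no anti-periplanar hydrogen for base-induced elimination.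

Step 11
Reactants: 16 (5S,6S,8S,9S)-2,8-dibromo-9-chloro-1,1,5,9-tetramethylspiro[5.5]undec-2-ene
Product: 17 (2R,5S,6S,8S,9S)-2,8-dibromo-9-chloro-1,1,5,9-tetramethylspiro[5.5]undecane
Conditions: Mn(dpm)3 (10 mol %; dpm = 2,2,6,6-tetramethylheptane-3,5-dionate), PhSiH3, t-BuOOH, i-PrOH, rt
Reagents that add atoms: none
Why: Metal-hydride hydrogen-atom-transfer hydrogenation of an alkenyl bromide: H adds to C3, and the α-bromo radical at C2 should be quenched so that bromine ends equatorial on the ring A chair whose 5-methyl is held axial by ring B, that is cis to the 5-methyl (2R); these radical conditions leave alkyl bromides and chlorides intact.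

**Compound list**

1 | 1-(4-hydroxyphenyl)propan-2-one | CC(=O)Cc1ccc(O)cc1 | starting material
2 | 1-[4-(tert-butyldimethylsilyloxy)phenyl]propan-2-one | CC(=O)Cc1ccc(O[Si](C)(C)C(C)(C)C)cc1 | intermediate
3 | 3-[4-(tert-butyldimethylsilyloxy)phenyl]butan-2-one (racemic, not isolated) | CC(=O)C(C)c1ccc(O[Si](C)(C)C(C)(C)C)cc1 | intermediate
4 | 3-[4-(tert-butyldimethylsilyloxy)phenyl]-3-methylbutan-2-one | CC(=O)C(C)(C)c1ccc(O[Si](C)(C)C(C)(C)C)cc1 | intermediate
5 | (R)-2-methyloxirane | C[C@@H]1CO1 | starting material
6 | lithium 3-[4-(tert-butyldimethylsilyloxy)phenyl]-3-methylbut-1-en-2-olate (not isolated) | [Li+].[O-]C(=C)C(C)(C)c1ccc(O[Si](C)(C)C(C)(C)C)cc1 | intermediate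
7 | (6R)-6-hydroxy-2-methyl-2-[4-(tert-butyldimethylsilyloxy)phenyl]heptan-3-one | C[C@@H](O)CCC(=O)C(C)(C)c1ccc(O[Si](C)(C)C(C)(C)C)cc1 | intermediate
8 | (2R)-6-methyl-5-oxo-6-[4-(tert-butyldimethylsilyloxy)phenyl]heptan-2-yl methanesulfonate | C[C@@H](OS(C)(=O)=O)CCC(=O)C(C)(C)c1ccc(O[Si](C)(C)C(C)(C)C)cc1 | intermediate
9 | tetrabutylammonium 4-[(6R)-6-(methanesulfonyloxy)-2-methyl-3-oxoheptan-2-yl]phenolate (not isolated) | C[C@@H](OS(C)(=O)=O)CCC(=O)C(C)(C)c1ccc([O-])cc1.CCCC[N+](CCCC)(CCCC)CCCC | intermediate
10 | (5S)-1,1,5-trimethylspiro[5.5]undeca-7,10-diene-2,9-dione | C[C@H]1CCC(=O)C(C)(C)C12C=CC(=O)C=C2 | intermediate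
11 | (5S)-1,1,5-trimethylspiro[5.5]undecane-2,9-dione | C[C@H]1CCC(=O)C(C)(C)C12CCC(=O)CC2 | intermediate
12 | (5S,6S,8S)-8-bromo-1,1,5-trimethylspiro[5.5]undecane-2,9-dione | C[C@H]1CCC(=O)C(C)(C)[C@]12CCC(=O)[C@@H](Br)C2 | intermediate
13 | (5S,6S,8S,9S)-8-bromo-9-hydroxy-1,1,5,9-tetramethylspiro[5.5]undecan-2-one | C[C@H]1CCC(=O)C(C)(C)[C@]12CC[C@](C)(O)[C@@H](Br)C2 | intermediate
14 | chlorosulfite of 13 (9-O-S(O)Cl, not isolated) | C[C@H]1CCC(=O)C(C)(C)[C@]12CC[C@](C)(OS(Cl)=O)[C@@H](Br)C2 | intermediate
15 | (5S,6S,8S,9S)-8-bromo-9-chloro-1,1,5,9-tetramethylspiro[5.5]undecan-2-one | C[C@H]1CCC(=O)C(C)(C)[C@]12CC[C@](C)(Cl)[C@@H](Br)C2 | intermediate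
16 | (5S,6S,8S,9S)-2,8-dibromo-9-chloro-1,1,5,9-tetramethylspiro[5.5]undec-2-ene | C[C@H]1CC=C(Br)C(C)(C)[C@]12CC[C@](C)(Cl)[C@@H](Br)C2 | intermediate
17 | (2R,5S,6S,8S,9S)-2,8-dibromo-9-chloro-1,1,5,9-tetramethylspiro[5.5]undecane | C[C@H]1CC[C@@H](Br)C(C)(C)[C@]12CC[C@](C)(Cl)[C@@H](Br)C2 | target

**Step count and risks**

Total step count: 11. Longest linear sequence: 11 steps (from 1).

Steps most likely to fail:

- **Step 5.** The phenoxide (or fluoride) may deprotonate the methylene next to the ketone, whose enolate then closes a cyclopropane onto the mesylate carbon, or the mesylate may eliminate before the slower six-membered para-alkylation occurs. Fallback: the enolisable carbonyl is masked before ring closure. Starting from 8, ketalisation (MeOSiMe3, cat. Me3SiOTf, CH2Cl2, −78 °C) should give the dimethyl ketal mesylate F1. Bu4NF in THF then performs the same para-alkylative dearomatisation on a substrate without an acidic C–H next to a carbonyl and should give the spirodienone ketal F2. Mild aqueous acid (oxalic acid, THF–H2O) releases the ketone and returns to 10.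

- **Step 9.** The tertiary chlorosulfite may ionise to a free cation that loses a proton or takes up chloride from the axial face, so that the configuration at C9 is lost. Fallback: bromine and chlorine are added together to a C8=C9 alkene, where anti opening of a bromonium ion fixes their trans relationship. Starting from 11, desymmetrising deprotonation with lithium (R,R)-bis(1-phenylethyl)amide (THF, −78 °C) and trapping with PhNTf2 should give the enol triflate F5. Me2CuLi (THF, −20 °C) replaces the triflate by methyl and gives the trisubstituted alkene F6. N-Bromosuccinimide with Et4NCl (CH2Cl2, −78 °C) then adds bromine to C8 and chlorine to the tertiary C9 and rejoins the route at 15; the facial course of this addition would have to be checked.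

- **Step 7.** The chiral amine may not tell the two α-methylenes of the C9 ketone apart well enough (mismatched double diastereoselection), and a second bromination may follow. Fallback: the two halves of ring B are differentiated one stage earlier by an enzyme, and bromine is then delivered to a regiodefined enol ether. Starting from 10, an ene-reductase of the old-yellow-enzyme family (NADPH recycled with glucose and glucose dehydrogenase, buffer) should reduce only the C10=C11 double bond and give the enone F3. 1,4-Hydrosilylation (Et3SiH, cat. RhCl(PPh3)3) gives the triethylsilyl enol ether F4 with the double bond fixed between C8 and C9. N-Bromosuccinimide (THF, −78 °C) then brominates C8 and rejoins the route at 12.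

Further compounds
F1 | step 5 | (2R)-5,5-dimethoxy-6-methyl-6-[4-(tert-butyldimethylsilyloxy)phenyl]heptan-2-yl methanesulfonate | C[C@@H](OS(C)(=O)=O)CCC(OC)(OC)C(C)(C)c1ccc(O[Si](C)(C)C(C)(C)C)cc1
F2 | step 5 | (5S)-2,2-dimethoxy-1,1,5-trimethylspiro[5.5]undeca-7,10-dien-9-one (locants as in 10) | C[C@H]1CCC(OC)(OC)C(C)(C)C12C=CC(=O)C=C2
F3 | step 7 | (5S,6R)-1,1,5-trimethylspiro[5.5]undec-7-ene-2,9-dione | C[C@H]1CCC(=O)C(C)(C)[C@]12CCC(=O)C=C2
F4 | step 7 | (5S,6S)-1,1,5-trimethyl-9-(triethylsilyloxy)spiro[5.5]undec-8-en-2-one | C[C@H]1CCC(=O)C(C)(C)[C@]12CCC(O[Si](CC)(CC)CC)=CC2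
F5 | step 9 | (5S,6S)-1,1,5-trimethyl-2-oxospiro[5.5]undec-8-en-9-yl trifluoromethanesulfonate | C[C@H]1CCC(=O)C(C)(C)[C@]12CCC(OS(=O)(=O)C(F)(F)F)=CC2
F6 | step 9 | (5S,6S)-1,1,5,9-tetramethylspiro[5.5]undec-8-en-2-one | C[C@H]1CCC(=O)C(C)(C)[C@]12CCC(C)=CC2
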